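(The rate constants are invented.)

The easy mistake here is to take the coupling partner's charge as enough for an equal charge of starting material, when each intermediate B takes two partners.

    starting material + coupling partner → intermediate A (k1 = 100 L mol⁻¹ s⁻¹)
    coupling partner + intermediate A → intermediate B (k2 = 410 L mol⁻¹ s⁻¹)
    intermediate B → intermediate C (k3 = 0.0063 s⁻¹)
    intermediate B ⇌ intermediate D (K4 = 14, k4 = 0.045 s⁻¹)
    intermediate D → target (k5 = 9.5 × 10⁻⁴ s⁻¹)
    intermediate C ⇌ intermediate E (K6 = 0.99, k6 = 8.9 × 10⁻⁴ s⁻¹)
    intermediate A → decomposed reagent (k7 = 0.013 s⁻¹)

| setting | autumn | noon | winter | dusk |
|---|---|---|---|---|
| starting material | 0.30 mM | 0.50 mM | 0.80 mM | 1.2 mM |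
| coupling partner | 0.500 mM | 0.500 mM | 0.500 mM | 0.500 mM |
| time | 4.0 min | 4.0 min | 4.0 min | 4.0 min |

- "hardly changes" means that all values lie within two and a half points (for a concentration: within two and a half percent of the largest)
- run time (autumn): 4.0 min

* [target] at the end for autumn, noon, winter, dusk, in this order
* how the row runs (rises, then falls / rises all the way / hardly changes / falls all the way / falls, then rises)

First I take the flask with step 7 switched off. Each intermediate B then costs two partners, so the line to target receives at most half of the partner charge, which is 83.3% of the starting material charged in autumn and 20.8% at dusk. Even if that amount stood as intermediate D from the first moment, step 5 has a half-life of 12.2 min, longer than the 4.0 min allowed, and turns just 20.4% of it into target. My ceilings are therefore 17.0% of the charge in autumn and 4.25% at dusk. Next I take the opposite flask, where step 7 is so quick that intermediate A never meets a second partner. Each partner spent then ends as decomposed reagent, and the line to target stays empty.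

To place the real flask between these, I compare the two fates of intermediate A at the start. Step 2 over step 7 is 15.8 with the partner as charged, so the flask begins near the first version. But this ratio falls in step with the partner. The fraction of the partner charge at which steps 2 and 7 use intermediate A equally is 6.34%; I call it the tie level.

Autumn and dusk have the same tie level, with the same partner charge, but the clocks differ. At the first moment step 1 acts on the partner with a pseudo-first-order rate constant of 1.80 min⁻¹ in autumn and, larger, 7.20 min⁻¹ at dusk; these values hold for the start, since starting material is consumed as the flask runs. So I expect dusk to reach the tie level sooner and to fall furthest under its ceiling. Autumn's clock at the start is also slower than noon's, so I expect its intermediates to reach step 5 later and its target in mM to stand close to noon's, and I commit to a slight rise at most before the fall.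

The forecast gives 0.03 mM, 0.03 mM, 0.027 mM and 0.023 mM, a row that rises, then falls, and calls the early rise “a close call from a rough hand estimate”.

The flask gives 0.0278 mM, 0.0286 mM, 0.0261 mM and 0.0228 mM, a row that rises, then falls, turning at 0.41 mM of starting material. In autumn the partner stands at 9.89% of its charge after 2.00 min, above the tie level, and at 4.24% after 4.00 min, below it. At noon the partner is down to 0.610% after 2.00 min, so dividing by the tie level gives step 2 over step 7 as 0.0962, and step 7 takes 91.2% of the intermediate A consumed at that moment.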